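**Assumptions (one line each)**
- The target has no stereocenters, so no enantiomer needs to be set. The prenyl CMe2 terminus has two identical methyls and the pyran C=C is endocyclic.
- In the chromene diol 5, the 7-OH is less hindered than the peri 5-OH, so one equivalent of MOMCl protects it selectively.

**Retrosynthesis**
1. Cathafuran C is 5-(6-hydroxybenzofuran-2-yl)-6-prenyl-7-hydroxy-2,2-dimethylchromene. The benzofuran ring is formed last, by acid cyclodehydration of an o-hydroxybenzyl aryl ketone (deoxybenzoin). This step also removes all MOM groups.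
2. The hindered aryl–C2 bond is made as a ketone α-C–C bond. A Pd-catalysed α-arylation joins an acetophenone (ring A) to 1-bromo-2,4-bis(MOMO)benzene (ring B), avoiding a Suzuki or Sonogashira coupling at the hindered biaryl carbon.
3. Ring A is built from phloroglucinol. Its 1,3,5-trioxygenation lets the future biaryl carbon start as a C–OH. That OH becomes a triflate and then the acetyl group, and the prenyl and pyran positions are fixed by symmetry.
4. Ring order: C-prenylation, then pyran annulation with prenal, then benzofuran closure.

**Route**

**Step 1**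
Reactants: 1 (phloroglucinol), 2 (prenyl bromide)
Product: 3 (2-prenylphloroglucinol, 2-(3-methylbut-2-enyl)benzene-1,3,5-triol)
Conditions: 1 (3 equiv), NaOH (1 equiv), THF/H2O, 0 °C; add 2 (1 equiv); rt, 2 h
Reagents that add atoms: prenyl bromide, CC(C)=CCBr
Why: Phloroglucinol is a carbon nucleophile in aqueous base (phenoxide C-alkylation, Friedel–Crafts-type). Excess phloroglucinol limits poly-prenylation, and all three ring CH positions are equivalent, so there is no regiochemical issue.

**Step 2**
Reactants: 3, 4 (3-methylbut-2-enal, prenal)
Product: 5 (6-prenyl-2,2-dimethyl-2H-chromene-5,7-diol)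
Conditions: 4 (1.2 equiv), pyridine, 130 °C, sealed tube, 16 h
Reagents that add atoms: prenal, CC(C)=CC=O
Why: Phenol–enal condensation (Knoevenagel-type C–C bond formation followed by o-quinone-methide 6π-oxa-electrocyclization) gives the 2,2-dimethylchromene. C4 and C6 of 3 are equivalent. Closure onto the OH para to the prenyl group (OH-5) avoids the gem-dimethyl/prenyl clash of the alternative 8-prenyl isomer. This places the prenyl group at C6 between the two OH groups.

**Step 3**
Reactants: 5, 6 (MOMCl)
Product: 7 (7-O-MOM ether of 5: 5-hydroxy-7-(methoxymethoxy)-6-prenyl-2,2-dimethyl-2H-chromene)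
Conditions: MOMCl (1.0 equiv), i-Pr2NEt (1.1 equiv), CH2Cl2, −10 → 0 °C
Reagents that add atoms: chloromethyl methyl ether, ClCOC
Why: Kinetic mono-alkylation of the more accessible 7-OH leaves the 5-OH, flanked by the prenyl group and the peri pyran CH, free for triflation. The regioisomer and bis-ether are removed by chromatography.

**Step 4**
Reactants: 7, 8 (Tf2O)
Product: 9 (5-triflate of 7)
Conditions: Tf2O (1.3 equiv), pyridine, CH2Cl2, 0 °C
Reagents that add atoms: triflic anhydride, O=S(=O)(OS(=O)(=O)C(F)(F)F)C(F)(F)F
Why: Standard phenol triflation. The MOM ether, prenyl group and chromene survive the pyridine-buffered conditions, and this converts the phloroglucinol C–OH into a cross-coupling handle.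

**Step 5**
Reactants: 9, 10 (n-butyl vinyl ether)
Product: 11 (1-[7-(methoxymethoxy)-2,2-dimethyl-6-prenyl-2H-chromen-5-yl]ethan-1-one)
Conditions: (i) 10 (5 equiv), Pd(OAc)2 (5 mol%), dppp (10 mol%), Et3N, DMF, 80 °C; (ii) 1 M HCl, THF, rt, 15 min
Reagents that add atoms: butyl vinyl ether, C=COCCCC (its CH2=CH–O unit becomes the acetyl group)
Why: The cationic Mizoroki–Heck pathway (Cabri) gives the α-arylated enol ether with hindered triflates, and mild hydrolysis unmasks the methyl ketone. Intramolecular Heck cyclisation onto the prenyl or pyran alkenes would require a strained 4-exo or 5-endo closure, so it is disfavoured.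

**Step 6**
Reactants: 12 (4-bromoresorcinol), 6 (MOMCl)
Product: 13 (1-bromo-2,4-bis(methoxymethoxy)benzene)
Conditions: NaH (2.4 equiv), DMF, 0 °C; MOMCl (2.4 equiv), 0 °C → rt
Reagents that add atoms: chloromethyl methyl ether, ClCOC
Why: Williamson-type acetal protection. Br is ortho to one O and para to the other, which is the substitution pattern required for the 6-oxygenated benzofuran (ortho O becomes O1, para O becomes the 6-OH).

**Step 7**
Reactants: 11, 13
Product: 14 (2-[2,4-bis(MOMO)phenyl]-1-[7-(MOMO)-2,2-dimethyl-6-prenyl-2H-chromen-5-yl]ethan-1-one)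
Conditions: 11 (1.0 equiv), 13 (1.2 equiv), Pd2(dba)3 (3 mol%), XPhos (12 mol%), NaOt-Bu (2.2 equiv), toluene, 80 °C
Reagents that add atoms: none (the aryl bromide 13 is listed as a reactant)
Why: Buchwald–Hartwig ketone α-arylation. Only the unhindered COCH3 is enolisable, and the 2,6-disubstituted aroyl group suppresses self-condensation. The ortho-substituted aryl bromide slows a second arylation, which is controlled further by the 1.0:1.2 stoichiometry. No stereocentre is formed.

**Step 8**
Reactants: 14
Product: 15 (Cathafuran C)
Conditions: (i) 3 M HCl, THF/MeOH (2:1), 50 °C, 4 h; (ii) solvent swap, TsOH·H2O (0.2 equiv), toluene, 80 °C, 1 h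
Reagents that add atoms: none
Why: MOM acetal hydrolysis liberates the o-hydroxybenzyl ketone. The phenol adds to the ketone to give a hemiketal, and acid-catalysed dehydration (cyclodehydration) aromatises it to the 2-arylbenzofuran. The para-oxygen on ring B assists this. The product is achiral.

**Verification**
- The ring A pattern in 15 is C5 (benzofuranyl), C6 (prenyl), C7 (OH), C8 (H), C8a (pyran O), C4a–C4=C3–C2Me2. This matches the target SMILES.
- The benzofuran has its 6-OH and C3–H, as in the target.
- Atom count: 14 (after loss of the three MOM groups, C24H26O5) minus H2O gives C24H24O4. This matches the target formula.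
- Protecting groups: the MOM groups survive Steps 4, 5 and 7 and are removed only in Step 8.

**Compound list**
1 | phloroglucinol | Oc1cc(O)cc(O)c1 | starting material
2 | prenyl bromide | CC(C)=CCBr | starting material
3 | 2-prenylphloroglucinol | CC(C)=CCc1c(O)cc(O)cc1O | intermediate
4 | 3-methylbut-2-enal (prenal) | CC(C)=CC=O | starting material
5 | 6-prenyl-2,2-dimethyl-2H-chromene-5,7-diol | CC(C)=CCc1c(O)cc2OC(C)(C)C=Cc2c1O | intermediate
6 | chloromethyl methyl ether (MOMCl) | ClCOC | starting material
7 | 5-hydroxy-7-(MOMO)-6-prenyl-2,2-dimethylchromene | CC(C)=CCc1c(OCOC)cc2OC(C)(C)C=Cc2c1O | intermediate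
8 | triflic anhydride | O=S(=O)(OS(=O)(=O)C(F)(F)F)C(F)(F)F | starting material
9 | 5-triflate of 7 | CC(C)=CCc1c(OCOC)cc2OC(C)(C)C=Cc2c1OS(=O)(=O)C(F)(F)F | intermediate
10 | n-butyl vinyl ether | C=COCCCC | starting material
11 | 5-acetyl-7-(MOMO)-6-prenyl-2,2-dimethylchromene | CC(=O)c1c(CC=C(C)C)c(OCOC)cc2OC(C)(C)C=Cc12 | intermediate
12 | 4-bromoresorcinol | Oc1ccc(Br)c(O)c1 | starting material
13 | 1-bromo-2,4-bis(MOMO)benzene | COCOc1ccc(Br)c(OCOC)c1 | intermediate
14 | tris-MOM deoxybenzoin | COCOc1ccc(CC(=O)c2c(CC=C(C)C)c(OCOC)cc3OC(C)(C)C=Cc23)c(OCOC)c1 | intermediate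
15 | Cathafuran C | CC(C)=CCc1c(O)cc2c(c1-c1cc3ccc(O)cc3o1)C=CC(C)(C)O2 | target

**Totals:** 8 steps in total; the longest linear sequence is 7 steps (1 → 3 → 5 → 7 → 9 → 11 → 14 → 15).

**Three steps most likely to fail**
1. **Step 7 (α-arylation of the hindered ketone).** It risks diarylation or low conversion. Fallback: use triflate 9 in a Suzuki–Miyaura coupling with 6-(MOMO)benzofuran-2-yl-Bpin (Pd/SPhos), then remove the MOM groups. This forms the biaryl bond first instead of building the benzofuran from a ketone.
2. **Step 2 (pyran regiochemistry, with the Step 1 prenylation yield).** The 8-prenyl isomer may form, and mono-prenylation may be poor. Fallback: prenylate 1,3,5-tris(MOMO)benzene by lithiation and prenyl bromide/CuI, then deprotect to 3. Close the pyran stepwise by C-acylation with senecioyl chloride, oxa-Michael ring closure to the chromanone, NaBH4 reduction and dehydration, so the regioisomers can be separated at the crystalline chromanone stage.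
3. **Step 8 (acid cascade).** The chromene or prenyl group may be damaged, or the deoxybenzoin may cyclise incompletely. Fallback: use TIPS instead of MOM on all three phenols. Remove them with TBAF, then dehydrate the hemiketal under neutral conditions with Martin sulfurane.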